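**Retrosynthetic overview**

1. Feature: ring A (C1, C5, C6, C7, C8, C9, C10) carries the C5=C6 olefin, oxygen on C8 and the trans pair C1/C10, so it is a masked 1,4-cycloheptadiene. Cutting C1–C10 and rejoining C6–C8 gives a cis-1,2-dialkenyl silyloxycyclopropane (C6, C7, C8) whose C7 arm is trans to both alkenyl groups.
2. The cyclopropane comes from an enantioselective intramolecular cyclopropanation of an E-allyl diazoacetate. The fused lactone ties C5 and C9 cis, bridgehead hydroxylation puts oxygen on C8, a lactol Wittig reaction gives the Z-propenyl group, and the C5 carbinol is grown into the E-alkenyl arm (alkyne, ynone reduction for C2, hydroalumination–iodination, methyl coupling).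
3. Ring order: cyclopropane (step 5), ring A by Cope rearrangement (step 19), ring B lactone on C7/C8 (step 22), then the C13 methylene, the C4 acetate and the C2 angelate.
4. C12 is carried through the rearrangement as a silyl-protected primary alcohol (in place of an ester) and is oxidised when ring B is closed; C2/C4 are masked as an acetonide.

Key step: step 19

Remark: locants C1–C15 in names are those of the target skeleton (C2–C4 side chain on C1, C11–C13 lactone carbons, C14 on C10, C15 on C5). TBS = tert-butyldimethylsilyl, TES = triethylsilyl. R/S descriptors that change between intermediates reflect priority changes only.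

Assumption: Rh2(4S-MPPIM)4 (dirhodium tetrakis[methyl (4S)-2-oxo-3-(3-phenylpropanoyl)imidazolidine-4-carboxylate]) is taken to give the (1R,5S,6S) lactone, as the S-configured carboxamidates do with simpler E-allyl diazoacetates; if the sense is opposite, the 4R catalyst is used.

**Route**

Step 1
Reactants: 1 tert-butyl(but-3-yn-1-yloxy)dimethylsilane
Product: 3 5-(TBS-oxy)pent-2-yn-1-ol, via lithium acetylide 2 (not isolated)
Conditions: n-BuLi, THF, −78 °C; (CH2O)n, −78 °C to rt
Reagents that add atoms: formaldehyde (as paraformaldehyde), C=O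
Why: Addition of the lithium acetylide to formaldehyde (carbonyl alkynylation) adds C5 as a propargylic alcohol and leaves the silyl ether untouched.

Step 2
Reactants: 3 5-(TBS-oxy)pent-2-yn-1-ol
Product: 4 (E)-5-(TBS-oxy)pent-2-en-1-ol
Conditions: NaAlH2(OCH2CH2OCH3)2, THF, 0 °C to rt
Reagents that add atoms: none
Why: Alkoxide-directed trans-hydroalumination of the propargylic alcohol followed by protonolysis should give the E-olefin C6=C7 only, and this geometry later fixes the trans relation of C6 and C7 on the cyclopropane.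

Step 3
Reactants: 4 (E)-5-(TBS-oxy)pent-2-en-1-ol
Product: 5 (E)-5-(TBS-oxy)pent-2-en-1-yl bromoacetate
Conditions: BrCH2COBr, NaHCO3, MeCN, 0 °C
Reagents that add atoms: bromoacetyl bromide, BrCC(Br)=O
Why: Acylation of the primary allylic alcohol by the acyl bromide under bicarbonate buffering (esterification) is fast and leaves the silyl ether and olefin intact.

Step 4
Reactants: 5 (E)-5-(TBS-oxy)pent-2-en-1-yl bromoacetate
Product: 6 (E)-5-(TBS-oxy)pent-2-en-1-yl diazoacetate
Conditions: N,N′-ditosylhydrazine, DBU, THF, 0 °C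
Reagents that add atoms: N,N′-bis(4-methylphenylsulfonyl)hydrazine, Cc1ccc(cc1)S(=O)(=O)NNS(=O)(=O)c1ccc(C)cc1
Why: N-Alkylation of the bis-sulfonylhydrazine by the bromoacetate and base-induced loss of two sulfinates (diazo formation from a 1,2-bis-sulfonylhydrazine) gives the diazoacetate under conditions mild enough for the allylic ester.

Step 5
Reactants: 6 (E)-5-(TBS-oxy)pent-2-en-1-yl diazoacetate
Product: 7 (1R,5S,6S)-6-[2-(TBS-oxy)ethyl]-3-oxabicyclo[3.1.0]hexan-2-one
Conditions: Rh2(4S-MPPIM)4 (1 mol %), CH2Cl2, reflux, slow addition of 6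
Reagents that add atoms: none
Why: Intramolecular rhodium-carbenoid cyclopropanation of the allylic olefin is stereospecific, so the E-olefin gives the cis-fused lactone with the C7 arm exo, while the chiral carboxamidate ligands choose the olefin face and thereby set C6, C7 and C8 in one event.

Step 6
Reactants: 7 (1R,5S,6S)-6-[2-(TBS-oxy)ethyl]-3-oxabicyclo[3.1.0]hexan-2-one
Product: 9 (1S,5R,6S)-1-hydroxy-6-[2-(TBS-oxy)ethyl]-3-oxabicyclo[3.1.0]hexan-2-one, via lithium enolate 8 (not isolated)
Conditions: LiN(i-Pr)2, THF, −78 °C; 2-(phenylsulfonyl)-3-phenyloxaziridine, −78 °C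
Reagents that add atoms: 2-(phenylsulfonyl)-3-phenyloxaziridine, O=S(=O)(c1ccccc1)N1OC1c1ccccc1
Why: Electrophilic α-hydroxylation of the lactone enolate by the N-sulfonyloxaziridine can only take place on the exo face of the pyramidal bridgehead carbanion held in the bicycle, so oxygen enters C8 with retention, cis to the C7 arm and trans to C5.

Step 7
Reactants: 9 (1S,5R,6S)-1-hydroxy-6-[2-(TBS-oxy)ethyl]-3-oxabicyclo[3.1.0]hexan-2-one
Product: 10 (1S,5R,6S)-1-(TBS-oxy)-6-[2-(TBS-oxy)ethyl]-3-oxabicyclo[3.1.0]hexan-2-one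
Conditions: TBSOTf, 2,6-lutidine, CH2Cl2, 0 °C
Reagents that add atoms: tert-butyldimethylsilyl trifluoromethanesulfonate, CC(C)(C)[Si](C)(C)OS(=O)(=O)C(F)(F)F
Why: Silylation of the hindered tertiary alcohol with the silyl triflate and a non-nucleophilic pyridine base (silyl ether formation) protects the future cyclopropanol oxygen in the form needed for the rearrangement.

Step 8
Reactants: 10 (1S,5R,6S)-1-(TBS-oxy)-6-[2-(TBS-oxy)ethyl]-3-oxabicyclo[3.1.0]hexan-2-one
Product: 11 (1S,5R,6S)-1-(TBS-oxy)-6-[2-(TBS-oxy)ethyl]-3-oxabicyclo[3.1.0]hexan-2-ol (lactol; both C2 epimers)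
Conditions: i-Bu2AlH, CH2Cl2, −78 °C
Reagents that add atoms: none
Why: Partial reduction of the lactone with one equivalent of the aluminium hydride at low temperature stops at the lactol because the tetrahedral aluminate is stable until work-up.

Step 9
Reactants: 11 lactol
Product: 12 [(1R,2S,3S)-2-(TBS-oxy)-3-[2-(TBS-oxy)ethyl]-2-[(Z)-prop-1-enyl]cyclopropyl]methanol
Conditions: EtPPh3Br, KN(SiMe3)2, THF, −78 to 0 °C
Reagents that add atoms: ethyltriphenylphosphonium bromide, CC[P+](c1ccccc1)(c1ccccc1)c1ccccc1.[Br-]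
Why: Wittig olefination of the open hydroxy aldehyde form of the lactol with the non-stabilised ethylidene ylide under salt-free conditions should give the Z-propenyl group (C9=C10, the future inward C14 methyl) and frees the C5 alcohol.

Step 10
Reactants: 12 cyclopropylmethanol
Product: 13 (1S,2S,3S)-2-(TBS-oxy)-3-[2-(TBS-oxy)ethyl]-2-[(Z)-prop-1-enyl]cyclopropane-1-carbaldehyde
Conditions: Dess–Martin periodinane, NaHCO3, CH2Cl2, 0 °C; used at once
Reagents that add atoms: none
Why: Dess–Martin oxidation of the primary cyclopropylcarbinol under bicarbonate buffering gives the aldehyde without acid that could open the silyloxycyclopropane, and the cold solution is used directly to avoid the hetero-Cope shift of the cis vinyl aldehyde.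

Step 11
Reactants: 13 cyclopropanecarbaldehyde
Product: 14 (1S,2S,3R)-1-(TBS-oxy)-2-[2-(TBS-oxy)ethyl]-3-ethynyl-1-[(Z)-prop-1-enyl]cyclopropane
Conditions: dimethyl (1-diazo-2-oxopropyl)phosphonate, K2CO3, MeOH, 0 °C to rt
Reagents that add atoms: dimethyl (1-diazo-2-oxopropyl)phosphonate, COP(=O)(OC)C(=[N+]=[N-])C(C)=O
Why: Seyferth–Gilbert homologation with the diazomethylphosphonate generated in situ by methanolysis turns the C5 aldehyde into the terminal alkyne (adding C1) under mild carbonate conditions that the silyl ethers tolerate.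

Step 12
Reactants: 15 methyl 3-hydroxypropanoate
Product: 16 3-hydroxy-N-methoxy-N-methylpropanamide
Conditions: MeNHOMe·HCl, i-PrMgCl, THF, −20 °C
Reagents that add atoms: N,O-dimethylhydroxylamine hydrochloride, CNOC.Cl
Why: Aminolysis of the methyl ester by the chloromagnesium amide of N,O-dimethylhydroxylamine (Weinreb amide formation) proceeds with the free hydroxyl simply carried as its alkoxide.

Step 13
Reactants: 16 3-hydroxy-N-methoxy-N-methylpropanamide
Product: 17 N-methoxy-N-methyl-3-(TES-oxy)propanamide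
Conditions: Et3SiCl, imidazole, CH2Cl2, 0 °C
Reagents that add atoms: chlorotriethylsilane, CC[Si](Cl)(CC)CC
Why: Silylation of the primary alcohol with the silyl chloride and imidazole gives a β-silyloxy amide whose triethylsilyl ether is later removable in the presence of TBS ethers.

Step 14
Reactants: 14 ethynylcyclopropane, 17 N-methoxy-N-methyl-3-(TES-oxy)propanamide
Product: 19 1-[(1R,2S,3S)-2-(TBS-oxy)-3-[2-(TBS-oxy)ethyl]-2-[(Z)-prop-1-enyl]cyclopropyl]-5-(TES-oxy)pent-1-yn-3-one, via lithium acetylide 18 (not isolated)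
Conditions: n-BuLi, THF, −78 °C; 17, −78 to 0 °C
Reagents that add atoms: none
Why: Acylation of the lithium acetylide by the Weinreb amide forms the C1–C2 bond and stops at the ketone because the chelated tetrahedral adduct only collapses on work-up.

Step 15
Reactants: 19 ynone
Product: 20 (3S)-1-[(1R,2S,3S)-2-(TBS-oxy)-3-[2-(TBS-oxy)ethyl]-2-[(Z)-prop-1-enyl]cyclopropyl]-5-(TES-oxy)pent-1-yn-3-ol
Conditions: Ru[(S,S)-TsDPEN](p-cymene) (2 mol %), i-PrOH, rt
Reagents that add atoms: none
Why: Asymmetric transfer hydrogenation of the ynone (Noyori-type reduction) sets C2 by catalyst control, the (S,S)-diamine complex delivering hydride to the face that gives the S carbinol when the alkynyl group takes the place of the π substituent.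

Step 16
Reactants: 20 propargylic alcohol
Product: 22 (1Z,3S)-1-[(1S,2S,3S)-2-(TBS-oxy)-3-[2-(TBS-oxy)ethyl]-2-[(Z)-prop-1-enyl]cyclopropyl]-1-iodo-5-(TES-oxy)pent-1-en-3-ol, via alkenylaluminate 21 (not isolated)
Conditions: NaAlH2(OCH2CH2OCH3)2, THF, 0 °C to rt; EtOAc; iodine, −78 °C
Reagents that add atoms: iodine, [I][I]
Why: Hydroxyl-directed trans-hydroalumination puts aluminium on C5 in a five-membered alkoxyaluminate and hydride on C1, and iodinolysis of the C–Al bond with retention gives the Z-iodoalkene in which C6 and C2 are already trans.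

Step 17
Reactants: 22 iodo allylic alcohol
Product: 24 (4S)-4-[(Z)-2-[(1S,2S,3S)-2-(TBS-oxy)-3-[2-(TBS-oxy)ethyl]-2-[(Z)-prop-1-enyl]cyclopropyl]-2-iodoethenyl]-2,2-dimethyl-1,3-dioxane, via iodo diol 23 (not isolated)
Conditions: PPTS, MeOH, 0 °C to rt; concentrate; 2,2-dimethoxypropane, PPTS, CH2Cl2, rt
Reagents that add atoms: 2,2-dimethoxypropane, COC(C)(C)OC
Why: Acid-catalysed methanolysis removes the primary triethylsilyl ether much faster than the TBS ethers and acetal exchange with 2,2-dimethoxypropane then ties the C2 and C4 hydroxyls into a 1,3-dioxane (acetonide formation).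

Step 18
Reactants: 24 iodoalkenyl acetonide
Product: 25 (4S)-4-[(E)-2-[(1R,2S,3S)-2-(TBS-oxy)-3-[2-(TBS-oxy)ethyl]-2-[(Z)-prop-1-enyl]cyclopropyl]prop-1-enyl]-2,2-dimethyl-1,3-dioxane (cis-dialkenyl silyloxycyclopropane)
Conditions: MeZnCl, Pd(PPh3)4 (5 mol %), THF, rt
Reagents that add atoms: methylzinc chloride, C[Zn]Cl
Why: Negishi cross-coupling of the alkenyl iodide with the methylzinc reagent replaces iodine by the C15 methyl with retention of olefin geometry, giving the E-trisubstituted C5=C1 olefin at room temperature.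

Step 19
Reactants: 25 cis-dialkenyl silyloxycyclopropane
Product: 26 ring A silyl enol ether: (1S,7S,10S)-8-(TBS-oxy)-7-[2-(TBS-oxy)ethyl]-1-[(4S)-2,2-dimethyl-1,3-dioxan-4-yl]-5,10-dimethylcyclohepta-5,8-diene (target locants)
Conditions: toluene, 2,6-di-tert-butyl-4-methylphenol (cat.), 120 °C, sealed tube, base-washed glass
Reagents that add atoms: none
Why: Heating should trigger a concerted suprafacial [3,3]-sigmatropic shift through the boat-shaped transition state that is the only one open to a cis-dialkenylcyclopropane, in which the C6–C8 ring bond breaks as the alkenyl termini C1 and C10 bond and the release of cyclopropane strain drives the reaction. The closest known reaction type is the cis-divinylcyclopropane to 1,4-cycloheptadiene (Cope) rearrangement, here with a silyloxy group on the breaking bond as in oxy-Cope substrates. Ring A is closed by this pericyclic ring expansion, the seven-membered ring growing out of the three-membered one through one new σ bond (C1–C10). C1 is set by the E geometry of C5=C1, which turns the C2 substituent outward, and C10 by the Z geometry of the propenyl group, which turns C14 inward, so the two are trans; both are tied to C7 because the C7 arm is anti to the alkenyl groups on the cyclopropane and therefore ends cis to the C1 side chain, the absolute sense coming from the cyclopropane made in step 5. The step needs the boat pathway to outrun a homodienyl hydrogen shift and epimerisation of the cyclopropane, which is secured by the cis relation of the two alkenyl groups, by the absence of any alkyl group cis to them (the inward methyl meets only C7–H) and by the donor silyloxy group, which also leaves C8 unambiguously as the enol ether carbon.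

Step 20
Reactants: 26 ring A silyl enol ether
Product: 27 (1S,7S,10R)-1-[(4S)-2,2-dimethyl-1,3-dioxan-4-yl]-7-(2-hydroxyethyl)-5,10-dimethylcyclohept-5-en-8-one (target locants)
Conditions: Bu4NF, AcOH (1:1), THF, 0 °C to rt
Reagents that add atoms: none
Why: Fluoride cleaves the enol silyl ether and the primary silyl ether, and the acetic acid buffer protonates the C8 enolate at C9 at once so that C7, which is α to the new ketone and allylic, neither epimerises nor lets the C5=C6 olefin move into conjugation (desilylation).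

Step 21
Reactants: 27 hydroxy ketone
Product: 28 (1S,7S,8R,10R)-1-[(4S)-2,2-dimethyl-1,3-dioxan-4-yl]-7-(2-hydroxyethyl)-5,10-dimethylcyclohept-5-en-8-ol (target locants)
Conditions: LiBH(s-Bu)3 (3 equiv), THF, −78 °C; NaOH, H2O2, 0 °C
Reagents that add atoms: none
Why: The bulky borohydride should attack the C8 ketone from the face opposite the neighbouring C7 arm (sterically controlled ketone reduction), giving the C8 alcohol cis to that arm as the ring B fusion requires.

Step 22
Reactants: 28 diol
Product: 30 cis-fused γ-lactone (rings A and B; 1S,2S,7S,8R,10R; C2/C4 acetonide), via lactol 29 (not isolated)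
Conditions: TEMPO (cat.), PhI(OAc)2, CH2Cl2, rt
Reagents that add atoms: none
Why: The oxoammonium oxidation is selective for the primary alcohol, the aldehyde is trapped by the cis C8 hydroxyl as a lactol and this is oxidised on to the cis-fused γ-lactone (oxidative lactonisation), which closes ring B in a 5-exo hemiacetalisation mode.

Step 23
Reactants: 30 γ-lactone
Product: 32 C11-(dimethylaminomethyl) lactone (C11 epimers), via lithium enolate 31 (not isolated)
Conditions: LiN(i-Pr)2, THF, −78 °C; N,N-dimethylmethyleneiminium iodide, −78 °C to rt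
Reagents that add atoms: N,N-dimethylmethyleneiminium iodide, C[N+](C)=C.[I-]
Why: Mannich reaction of the lactone enolate with the preformed iminium salt introduces C13 at C11, the only enolisable position.

Step 24
Reactants: 32 Mannich base
Product: 34 α-methylene lactone (1S,2S,7R,8R,10R; C2/C4 acetonide), via ammonium iodide 33 (not isolated)
Conditions: iodomethane, MeOH, rt; NaHCO3 (aq), CH2Cl2, rt
Reagents that add atoms: none
Why: Quaternisation of the amine and mild base-induced β-elimination of trimethylamine (Hofmann-type E1cB elimination) give the exocyclic C11=C13 methylene.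

Step 25
Reactants: 34 α-methylene lactone acetonide
Product: 35 C2,C4-diol of the α-methylene lactone
Conditions: AcOH/H2O/THF (3:1:1), 40 °C
Reagents that add atoms: none
Why: Aqueous acetic acid hydrolyses the acetonide (acetal hydrolysis) while the α-methylene lactone and the trisubstituted olefin are stable to this weak acid.

Step 26
Reactants: 35 diol
Product: 36 C4 acetate with free C2 hydroxyl
Conditions: AcCl, 2,4,6-collidine, CH2Cl2, −78 °C
Reagents that add atoms: acetyl chloride, CC(Cl)=O
Why: Acylation with acetyl chloride and a hindered pyridine base at low temperature is selective for the primary C4 hydroxyl over the secondary allylic C2 hydroxyl (chemoselective esterification).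

Step 27
Reactants: 36 C4 acetate, 37 angelic acid
Product: 39 CNP0163960.1, via mixed anhydride 38 (not isolated)
Conditions: 2,4,6-Cl3C6H2COCl, Et3N, toluene, rt; then 36, 80 °C
Reagents that add atoms: none
Why: Esterification through the mixed 2,4,6-trichlorobenzoic anhydride (Yamaguchi-type acylation) transfers the angeloyl group to the C2 hydroxyl without a nucleophilic catalyst, which should keep the Z olefin of the angelate from isomerising to the tiglate.

**Compound list**

1 | tert-butyl(but-3-yn-1-yloxy)dimethylsilane | C#CCCO[Si](C)(C)C(C)(C)C | starting material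
2 | lithium acetylide of 1 | [Li]C#CCCO[Si](C)(C)C(C)(C)C | intermediate
3 | 5-(TBS-oxy)pent-2-yn-1-ol | OCC#CCCO[Si](C)(C)C(C)(C)C | intermediate
4 | (E)-5-(TBS-oxy)pent-2-en-1-ol | OC/C=C/CCO[Si](C)(C)C(C)(C)C | intermediate
5 | (E)-5-(TBS-oxy)pent-2-en-1-yl bromoacetate | BrCC(=O)OC/C=C/CCO[Si](C)(C)C(C)(C)C | intermediate
6 | (E)-5-(TBS-oxy)pent-2-en-1-yl diazoacetate | [N-]=[N+]=CC(=O)OC/C=C/CCO[Si](C)(C)C(C)(C)C | intermediate
7 | (1R,5S,6S)-6-[2-(TBS-oxy)ethyl]-3-oxabicyclo[3.1.0]hexan-2-one | CC(C)(C)[Si](C)(C)OCC[C@H]1[C@@H]2COC(=O)[C@H]12 | intermediate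
8 | lithium enolate of 7 | CC(C)(C)[Si](C)(C)OCC[C@H]1[C@@H]2COC(O[Li])=C12 | intermediate
9 | (1S,5R,6S)-1-hydroxy-6-[2-(TBS-oxy)ethyl]-3-oxabicyclo[3.1.0]hexan-2-one | CC(C)(C)[Si](C)(C)OCC[C@H]1[C@@H]2COC(=O)[C@]12O | intermediate
10 | (1S,5R,6S)-1-(TBS-oxy)-6-[2-(TBS-oxy)ethyl]-3-oxabicyclo[3.1.0]hexan-2-one | CC(C)(C)[Si](C)(C)OCC[C@H]1[C@@H]2COC(=O)[C@]12O[Si](C)(C)C(C)(C)C | intermediate
11 | (1S,5R,6S)-1-(TBS-oxy)-6-[2-(TBS-oxy)ethyl]-3-oxabicyclo[3.1.0]hexan-2-ol (lactol) | CC(C)(C)[Si](C)(C)OCC[C@H]1[C@@H]2COC(O)[C@]12O[Si](C)(C)C(C)(C)C | intermediate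
12 | [(1R,2S,3S)-2-(TBS-oxy)-3-[2-(TBS-oxy)ethyl]-2-[(Z)-prop-1-enyl]cyclopropyl]methanol | CC(C)(C)[Si](C)(C)OCC[C@H]1[C@H](CO)[C@]1(O[Si](C)(C)C(C)(C)C)/C=C\C | intermediate
13 | (1S,2S,3S)-2-(TBS-oxy)-3-[2-(TBS-oxy)ethyl]-2-[(Z)-prop-1-enyl]cyclopropane-1-carbaldehyde | CC(C)(C)[Si](C)(C)OCC[C@H]1[C@H](C=O)[C@]1(O[Si](C)(C)C(C)(C)C)/C=C\C | intermediate
14 | (1S,2S,3R)-1-(TBS-oxy)-2-[2-(TBS-oxy)ethyl]-3-ethynyl-1-[(Z)-prop-1-enyl]cyclopropane | CC(C)(C)[Si](C)(C)OCC[C@H]1[C@H](C#C)[C@]1(O[Si](C)(C)C(C)(C)C)/C=C\C | intermediate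
15 | methyl 3-hydroxypropanoate | COC(=O)CCO | starting material
16 | 3-hydroxy-N-methoxy-N-methylpropanamide | CON(C)C(=O)CCO | intermediate
17 | N-methoxy-N-methyl-3-(TES-oxy)propanamide | CON(C)C(=O)CCO[Si](CC)(CC)CC | intermediate
18 | lithium acetylide of 14 | CC(C)(C)[Si](C)(C)OCC[C@H]1[C@H](C#C[Li])[C@]1(O[Si](C)(C)C(C)(C)C)/C=C\C | intermediate
19 | ynone (C5≡C1, C2 ketone, C4 OTES) | CC(C)(C)[Si](C)(C)OCC[C@H]1[C@H](C#CC(=O)CCO[Si](CC)(CC)CC)[C@]1(O[Si](C)(C)C(C)(C)C)/C=C\C | intermediate
20 | (2S)-propargylic alcohol (target locant C2) | CC(C)(C)[Si](C)(C)OCC[C@H]1[C@H](C#C[C@@H](O)CCO[Si](CC)(CC)CC)[C@]1(O[Si](C)(C)C(C)(C)C)/C=C\C | intermediate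
21 | sodium cyclic alkenyl(alkoxy)aluminate (Al on C5) | CC(C)(C)[Si](C)(C)OCC[C@H]1[C@H](C2=C[C@H](CCO[Si](CC)(CC)CC)O[Al-]2(OCCOC)OCCOC)[C@]1(O[Si](C)(C)C(C)(C)C)/C=C\C.[Na+] | intermediate
22 | (Z)-C5-iodo allylic alcohol (C2 S, C4 OTES) | CC(C)(C)[Si](C)(C)OCC[C@H]1[C@H](/C(I)=C/[C@@H](O)CCO[Si](CC)(CC)CC)[C@]1(O[Si](C)(C)C(C)(C)C)/C=C\C | intermediate
23 | (Z)-C5-iodo C2,C4-diol | CC(C)(C)[Si](C)(C)OCC[C@H]1[C@H](/C(I)=C/[C@@H](O)CCO)[C@]1(O[Si](C)(C)C(C)(C)C)/C=C\C | intermediate
24 | (Z)-C5-iodoalkenyl acetonide | CC(C)(C)[Si](C)(C)OCC[C@H]1[C@H](/C(I)=C/[C@H](CCO2)OC2(C)C)[C@]1(O[Si](C)(C)C(C)(C)C)/C=C\C | intermediate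
25 | cis-dialkenyl silyloxycyclopropane (6R,7S,8S; 2S; C5=C1 E; C9=C10 Z) | CC(C)(C)[Si](C)(C)OCC[C@H]1[C@H](/C(C)=C/[C@H](CCO2)OC2(C)C)[C@]1(O[Si](C)(C)C(C)(C)C)/C=C\C | intermediate
26 | ring A C8 silyl enol ether (1S,2S,7S,10S) | CC(C)(C)[Si](C)(C)OC1=C[C@@H](C)[C@H]([C@H](CCO2)OC2(C)C)C(C)=C[C@@H]1CCO[Si](C)(C)C(C)(C)C | intermediate
27 | C8 ketone with free C12 hydroxyl (1S,2S,7S,10R) | O=C1C[C@@H](C)[C@H]([C@H](CCO2)OC2(C)C)C(C)=C[C@@H]1CCO | intermediate
28 | C8,C12-diol (1S,2S,7S,8R,10R) | O[C@@H]1C[C@@H](C)[C@H]([C@H](CCO2)OC2(C)C)C(C)=C[C@@H]1CCO | intermediate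
29 | C12 lactol (C12 epimers) | OC1O[C@@H]2C[C@@H](C)[C@H]([C@H](CCO3)OC3(C)C)C(C)=C[C@@H]2C1 | intermediate
30 | cis-fused γ-lactone (1S,2S,7S,8R,10R) | O=C1O[C@@H]2C[C@@H](C)[C@H]([C@H](CCO3)OC3(C)C)C(C)=C[C@@H]2C1 | intermediate
31 | lithium enolate of 30 | [Li]OC1O[C@@H]2C[C@@H](C)[C@H]([C@H](CCO3)OC3(C)C)C(C)=C[C@@H]2C=1 | intermediate
32 | C11-(dimethylaminomethyl) lactone (C11 epimers) | O=C1O[C@@H]2C[C@@H](C)[C@H]([C@H](CCO3)OC3(C)C)C(C)=C[C@@H]2C1CN(C)C | intermediate
33 | C11-(trimethylammoniomethyl) lactone iodide | O=C1O[C@@H]2C[C@@H](C)[C@H]([C@H](CCO3)OC3(C)C)C(C)=C[C@@H]2C1C[N+](C)(C)C.[I-] | intermediate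
34 | α-methylene lactone acetonide (1S,2S,7R,8R,10R) | O=C1O[C@@H]2C[C@@H](C)[C@H]([C@H](CCO3)OC3(C)C)C(C)=C[C@@H]2C1=C | intermediate
35 | α-methylene lactone C2,C4-diol | O=C1O[C@@H]2C[C@@H](C)[C@H]([C@H](CCO)O)C(C)=C[C@@H]2C1=C | intermediate
36 | α-methylene lactone C4 acetate, C2 alcohol | O=C1O[C@@H]2C[C@@H](C)[C@H]([C@H](CCOC(C)=O)O)C(C)=C[C@@H]2C1=C | intermediate
37 | angelic acid ((Z)-2-methylbut-2-enoic acid) | C/C=C(/C)C(=O)O | starting material
38 | angelic 2,4,6-trichlorobenzoic anhydride | C/C=C(/C)C(=O)OC(=O)c1c(Cl)cc(Cl)cc1Cl | intermediate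
39 | CNP0163960.1 | C=C1C(=O)O[C@@H]2C[C@@H](C)[C@H]([C@H](CCOC(C)=O)OC(=O)/C(C)=C\C)C(C)=C[C@H]12 | target

**Step count and risks**

Total step count: 27 (25 in the main line, 2 for amide 17). Longest linear sequence: 25 steps (steps 1–11 and 14–27).

Steps most likely to fail:

1. Step 19. The inward C14 methyl raises the barrier of the boat transition state, so at the temperature needed a homodienyl hydrogen shift from C14 or loss of the enol silyl group could compete with ring expansion. Fallback: starting from 25, both silyl ethers are removed with Bu4NF in THF at −20 °C to give the cyclopropanol diol F1. Its potassium alkoxide (KN(SiMe3)2, 18-crown-6, THF, −78 to 0 °C) should undergo the charge-accelerated oxy-Cope rearrangement at low temperature, and buffered protonation of the resulting C8 enolate gives hydroxy ketone 27, where the route is rejoined.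

2. Step 6. Claisen-type self-condensation of the strained bridgehead enolate, or its addition to the sulfonimine by-product, may outrun oxygen transfer. Fallback: starting from 7, deprotonation with LiN(i-Pr)2 in the presence of TBSCl (internal quench, THF, −78 °C) gives the silyl ketene acetal F2. Epoxidation on its exo face with m-chloroperbenzoic acid (NaHCO3, CH2Cl2, −20 °C) and silyl migration (Rubottom oxidation) gives the silyloxy lactone 10 directly, where the route is rejoined.

3. Step 21. Hydride delivery from the face of the C7 arm, if the C10 methyl shields the other face, would give the C8 epimer. Fallback: starting from 27, the epimeric diol F3 formed in that case is oxidised at the primary alcohol to the hydroxy acid F4 (TEMPO, NaOCl (cat.), NaClO2, phosphate buffer, MeCN). Mitsunobu lactonisation (PPh3, diisopropyl azodicarboxylate, THF, 0 °C) then closes ring B with inversion at C8 and gives lactone 30, where the route is rejoined.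

**Further compounds**

F1 | step 19 | cyclopropanol diol from 25 (both silyl groups removed) | OCC[C@H]1[C@H](/C(C)=C/[C@H](CCO2)OC2(C)C)[C@]1(O)/C=C\C
F2 | step 6 | TBS ketene acetal of lactone 7 | CC(C)(C)[Si](C)(C)OCC[C@H]1[C@@H]2COC(O[Si](C)(C)C(C)(C)C)=C12
F3 | step 21 | C8-epimeric diol | O[C@H]1C[C@@H](C)[C@H]([C@H](CCO2)OC2(C)C)C(C)=C[C@@H]1CCO
F4 | step 21 | C8-epimeric hydroxy acid | O[C@H]1C[C@@H](C)[C@H]([C@H](CCO2)OC2(C)C)C(C)=C[C@@H]1CC(=O)O
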